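The retrosynthesis cuts, in order: O1–C6 of the 1,2-dioxane (back to a C3 hydroperoxide and a Z-C5=C6 alkene, with a C5–I bond that exists only between steps 18 and 19), O2–C3 (SN2 with inversion), C2–C3 (aldol), C8–C9 (sp3–sp2 coupling), and the C9 carbinol/C10 methylene pair (back to an epoxy alcohol).
The enabling feature lies in the ring O1–O2–C3–C4–C5–C6. The quaternary C6 (CH3, C7 arm, O1) sits 1,4 to the secondary C3 (O2, C2 side chain), and its methyl is trans to that side chain. Anti addition to a Z alkene through a chair with the C3 branch equatorial gives exactly this relation.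
In the forward direction, the C3–C8 chain with its Z alkene is cut out of a Birch diene and joined to a ring A bromo enal. Ring A is then completed, C1–C2 are added by aldol, the peroxide is installed, and the dioxane (the only ring built) closes in step 18.
C9 comes from a Sharpless epoxidation. C2 and C3 come from an Evans syn aldol, and C3 is then inverted by the peroxide nucleophile. C6 is relayed from C3 in the key step, and the alkene geometry comes from the six-membered ring of the diene.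

Key step: step 18

Remark: C1 is the ester carbonyl, C2–C8 the chain, C9 the ring A carbinol carbon and C10 the ring A carbon bearing =CH2; O2 sits on C3 and O1 on C6. The target is (2S,3S,6R,9S). CIP letters at C2, C5, C6 and C10 change along the route only where substituent ranks change. 2-Methoxyprop-2-yl hydroperoxide is not sold and is made in step 15.

Step 1
Reactants: 1 4-methylanisole
Product: 2 1-methoxy-4-methylcyclohexa-1,4-diene
Conditions: Li, NH3(l), t-BuOH, THF, −78 to −33 °C
Reagents that add atoms: none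
Why: Birch reduction of an anisole keeps both donor-substituted carbons sp2, so the unconjugated 1,4-diene results, in which the two ring CH2 groups on the methyl-bearing alkene (later C4 and C7) are locked cis.

Step 2
Reactants: 2 1-methoxy-4-methylcyclohexa-1,4-diene
Product: 4 methyl (3Z)-6-hydroxy-4-methylhex-3-enoate, via aldehyde ester 3 (not isolated)
Conditions: O3 (1 equiv), CH2Cl2–MeOH, −78 °C; Me2S; then NaBH4, 0 °C
Reagents that add atoms: ozone [O-][O+]=O
Why: Chemoselective ozonolysis: the enol ether alkene reacts far faster than the trialkyl alkene, its cleavage gives the C3 ester and the C8 aldehyde directly, borohydride reduces only the aldehyde, and the ring-derived Z geometry of C5=C6 is untouched.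

Step 3
Reactants: 4 methyl (3Z)-6-hydroxy-4-methylhex-3-enoate
Product: 5 methyl (3Z)-6-iodo-4-methylhex-3-enoate
Conditions: I2, PPh3, imidazole, CH2Cl2, 0 °C
Reagents that add atoms: iodine II
Why: Appel-type iodination is an SN2 displacement of an activated primary alkoxyphosphonium ion under nearly neutral conditions, which should leave the β,γ-unsaturated ester out of conjugation.

Step 4
Reactants: 6 2,2-dimethylcyclohexan-1-one
Product: 7 2-bromo-3,3-dimethylcyclohex-1-ene-1-carbaldehyde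
Conditions: PBr3, DMF, CHCl3, 0 to 60 °C; then ice–water
Reagents that add atoms: N,N-dimethylformamide CN(C)C=O; phosphorus tribromide BrP(Br)Br; water O
Why: Vilsmeier–Haack–Arnold bromoformylation: the ketone can enolise on one side only, so formylation there and replacement of the activated carbonyl oxygen by bromide should give a single β-bromo enal with the bromine on the future C9.

Step 5
Reactants: 5 methyl (3Z)-6-iodo-4-methylhex-3-enoate; 7 2-bromo-3,3-dimethylcyclohex-1-ene-1-carbaldehyde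
Product: 9 methyl (3Z)-6-(2-formyl-6,6-dimethylcyclohex-1-en-1-yl)-4-methylhex-3-enoate, via alkylzinc iodide 8 (not isolated)
Conditions: 5, Zn dust, LiCl, THF, 40 °C; then 7, Pd(OAc)2 (cat.), SPhos, THF, 25 to 50 °C
Reagents that add atoms: none
Why: Negishi sp3–sp2 coupling: zinc insertion tolerates the ester, the β-bromo enal adds readily to zerovalent palladium, and the bulky biaryl phosphine favours reductive elimination over β-hydride loss, so the C8–C9 bond forms without touching the Z alkene.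

Step 6
Reactants: 9 methyl (3Z)-6-(2-formyl-6,6-dimethylcyclohex-1-en-1-yl)-4-methylhex-3-enoate
Product: 10 methyl (3Z)-6-[2-(hydroxymethyl)-6,6-dimethylcyclohex-1-en-1-yl]-4-methylhex-3-enoate
Conditions: NaBH4, CeCl3·7H2O, MeOH, 0 °C
Reagents that add atoms: none
Why: Luche reduction delivers hydride 1,2 to the enal and is too mild to reduce the methyl ester.

Step 7
Reactants: 10 methyl (3Z)-6-[2-(hydroxymethyl)-6,6-dimethylcyclohex-1-en-1-yl]-4-methylhex-3-enoate
Product: 11 methyl (3Z)-6-[(1S,6S)-6-(hydroxymethyl)-2,2-dimethyl-7-oxabicyclo[4.1.0]heptan-1-yl]-4-methylhex-3-enoate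
Conditions: Ti(OiPr)4 (cat.), L-(+)-diethyl tartrate (cat.), t-BuOOH, 4 Å MS, CH2Cl2, −20 °C
Reagents that add atoms: tert-butyl hydroperoxide CC(C)(C)OO
Why: Sharpless asymmetric epoxidation oxidises only the alkene of the titanium-bound allylic alcohol, and L-(+)-diethyl tartrate directs oxygen to the face that gives the (1S,6S)-epoxide, which fixes the C9–O bond of the target.

Step 8
Reactants: 11 methyl (3Z)-6-[(1S,6S)-6-(hydroxymethyl)-2,2-dimethyl-7-oxabicyclo[4.1.0]heptan-1-yl]-4-methylhex-3-enoate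
Product: 12 methyl (3Z)-6-[(1S,6R)-6-(iodomethyl)-2,2-dimethyl-7-oxabicyclo[4.1.0]heptan-1-yl]-4-methylhex-3-enoate
Conditions: I2, PPh3, imidazole, Et2O–MeCN, 0 °C
Reagents that add atoms: iodine II
Why: Appel-type iodination of a 2,3-epoxy alcohol is a standard SN2 process that leaves the oxirane and both of its stereocentres intact.

Step 9
Reactants: 12 methyl (3Z)-6-[(1S,6R)-6-(iodomethyl)-2,2-dimethyl-7-oxabicyclo[4.1.0]heptan-1-yl]-4-methylhex-3-enoate
Product: 13 methyl (3Z)-6-[(1S)-1-hydroxy-2,2-dimethyl-6-methylidenecyclohexyl]-4-methylhex-3-enoate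
Conditions: Zn dust, AcOH, EtOH, 0 °C to rt
Reagents that add atoms: none
Why: Zinc inserts into the C–I bond and the β-oxirane C–O bond is expelled (reductive fragmentation of a 2,3-epoxy iodide), which creates the exocyclic methylene regiospecifically and leaves the C9–O bond, hence the S configuration, untouched.

Step 10
Reactants: 13 methyl (3Z)-6-[(1S)-1-hydroxy-2,2-dimethyl-6-methylidenecyclohexyl]-4-methylhex-3-enoate
Product: 14 methyl (3Z)-6-[(1S)-2,2-dimethyl-6-methylidene-1-(triethylsilyloxy)cyclohexyl]-4-methylhex-3-enoate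
Conditions: TESOTf, 2,6-lutidine, CH2Cl2, −78 to 0 °C
Reagents that add atoms: triethylsilyl trifluoromethanesulfonate CC[Si](CC)(CC)OS(=O)(=O)C(F)(F)F
Why: A silyl triflate with a hindered pyridine base silylates even congested tertiary alcohols, and the ether is needed to keep the C9 oxygen silent in step 18.

Step 11
Reactants: 14 methyl (3Z)-6-[(1S)-2,2-dimethyl-6-methylidene-1-(triethylsilyloxy)cyclohexyl]-4-methylhex-3-enoate
Product: 15 (3Z)-6-[(1S)-2,2-dimethyl-6-methylidene-1-(triethylsilyloxy)cyclohexyl]-4-methylhex-3-enal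
Conditions: i-Bu2AlH (1.1 equiv), CH2Cl2, −78 °C; MeOH, aq potassium sodium tartrate
Reagents that add atoms: none
Why: Partial reduction of a methyl ester with i-Bu2AlH stops at the aluminium hemiacetal at −78 °C, and the β,γ-unsaturated aldehyde released on work-up is used at once to avoid conjugation.

Step 12
Reactants: 15 (3Z)-6-[(1S)-2,2-dimethyl-6-methylidene-1-(triethylsilyloxy)cyclohexyl]-4-methylhex-3-enal; 16 (4S)-4-benzyl-3-propanoyl-1,3-oxazolidin-2-one
Product: 18 (4S)-4-benzyl-3-{(2S,3R,5Z)-8-[(1S)-2,2-dimethyl-6-methylidene-1-(triethylsilyloxy)cyclohexyl]-3-hydroxy-2,6-dimethyloct-5-enoyl}-1,3-oxazolidin-2-one, via boron enolate 17 (not isolated)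
Conditions: 16, Bu2BOTf, Et3N, CH2Cl2, −78 to 0 °C; 15, −78 to 0 °C; pH 7 buffer, MeOH, H2O2, 0 °C
Reagents that add atoms: none
Why: Evans syn aldol: the Z boron enolate reacts through a closed chair (Zimmerman–Traxler) transition state on the face left open by the benzyl group, which sets C2 as S and C3 as R.

Step 13
Reactants: 18 (4S)-4-benzyl-3-{(2S,3R,5Z)-8-[(1S)-2,2-dimethyl-6-methylidene-1-(triethylsilyloxy)cyclohexyl]-3-hydroxy-2,6-dimethyloct-5-enoyl}-1,3-oxazolidin-2-one
Product: 19 (2R,3R,5Z)-8-[(1S)-2,2-dimethyl-6-methylidene-1-(triethylsilyloxy)cyclohexyl]-2,6-dimethyloct-5-ene-1,3-diol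
Conditions: LiBH4, MeOH (1 equiv), Et2O, 0 °C
Reagents that add atoms: none
Why: Reductive cleavage of the N-acyl oxazolidinone with LiBH4 takes C1 to the alcohol level, where no β-elimination can follow activation of C3, without touching C2.

Step 14
Reactants: 19 (2R,3R,5Z)-8-[(1S)-2,2-dimethyl-6-methylidene-1-(triethylsilyloxy)cyclohexyl]-2,6-dimethyloct-5-ene-1,3-diol
Product: 20 (2R,3R,5Z)-1-(tert-butyldimethylsilyloxy)-8-[(1S)-2,2-dimethyl-6-methylidene-1-(triethylsilyloxy)cyclohexyl]-2,6-dimethyloct-5-en-3-ol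
Conditions: TBSCl (1.05 equiv), imidazole, CH2Cl2, 0 °C
Reagents that add atoms: tert-butyldimethylsilyl chloride C[Si](C)(Cl)C(C)(C)C
Why: Silylation with TBSCl is strongly rate-selective for the primary over the flanked secondary hydroxyl.

Step 15
Reactants: 21 2,3-dimethylbut-2-ene
Product: 22 2-hydroperoxy-2-methoxypropane
Conditions: O3, CH2Cl2–MeOH, −78 °C
Reagents that add atoms: ozone [O-][O+]=O; methanol CO
Why: Ozonolysis in methanol: the carbonyl oxide from the Criegee cleavage is trapped by the solvent to give the α-methoxy hydroperoxide, a monoprotected form of hydrogen peroxide.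

Step 16
Reactants: 20 (2R,3R,5Z)-1-(tert-butyldimethylsilyloxy)-8-[(1S)-2,2-dimethyl-6-methylidene-1-(triethylsilyloxy)cyclohexyl]-2,6-dimethyloct-5-en-3-ol; 22 2-hydroperoxy-2-methoxypropane
Product: 24 (2R,3S,5Z)-1-(tert-butyldimethylsilyloxy)-8-[(1S)-2,2-dimethyl-6-methylidene-1-(triethylsilyloxy)cyclohexyl]-3-[(2-methoxypropan-2-yl)peroxy]-2,6-dimethyloct-5-ene, via secondary triflate 23 (not isolated)
Conditions: Tf2O, 2,6-lutidine, CH2Cl2, −78 °C; then 22 (excess), KOt-Bu, THF, −78 to 0 °C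
Reagents that add atoms: none
Why: SN2 displacement of a secondary triflate by a peroxide anion, a weak base but strong α-effect nucleophile, should proceed with inversion and turn the (3R)-C–O bond into the (3S)-C–OO bond of the target.

Step 17
Reactants: 24 (2R,3S,5Z)-1-(tert-butyldimethylsilyloxy)-8-[(1S)-2,2-dimethyl-6-methylidene-1-(triethylsilyloxy)cyclohexyl]-3-[(2-methoxypropan-2-yl)peroxy]-2,6-dimethyloct-5-ene
Product: 25 (2R,3S,5Z)-1-(tert-butyldimethylsilyloxy)-8-[(1S)-2,2-dimethyl-6-methylidene-1-(triethylsilyloxy)cyclohexyl]-2,6-dimethyloct-5-en-3-yl hydroperoxide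
Conditions: AcOH–THF–H2O, 0 °C to rt
Reagents that add atoms: none
Why: The peroxyketal is an acetal-type group that hydrolyses under mild aqueous acid much faster than the primary TBS or the hindered tertiary TES ether.

Step 18
Reactants: 25 (2R,3S,5Z)-1-(tert-butyldimethylsilyloxy)-8-[(1S)-2,2-dimethyl-6-methylidene-1-(triethylsilyloxy)cyclohexyl]-2,6-dimethyloct-5-en-3-yl hydroperoxide
Product: 26 (3S,5S,6S)-3-[(2R)-1-(tert-butyldimethylsilyloxy)propan-2-yl]-6-{2-[(1S)-2,2-dimethyl-6-methylidene-1-(triethylsilyloxy)cyclohexyl]ethyl}-5-iodo-6-methyl-1,2-dioxane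
Conditions: NIS, CH2Cl2, −20 to 0 °C, dark
Reagents that add atoms: N-iodosuccinimide O=C1CCC(=O)N1I
Why: NIS transfers I+ reversibly to the electron-rich C5=C6 alkene and the terminal hydroperoxide oxygen opens the iodonium ion at C6 from the face opposite to iodine, which forms O1–C6 and leaves the temporary C5–I bond; the closest known reaction type is the halonium- or mercury-induced cyclisation of unsaturated hydroperoxides (cycloperoxyiodination). The single new ring, the 1,2-dioxane, closes in the 6-endo mode, because Markovnikov polarisation puts the positive charge on the tertiary C6, whereas 5-exo attack at the secondary C5 would lead to a 1,2-dioxolane. C6 is controlled by C3: in the chair-like transition state the branched C3 substituent sits equatorial, iodine must lie anti to the incoming O1 and is therefore equatorial, and the Z geometry then places the C7 arm (cis to C4) axial and the methyl equatorial, that is, trans to the C3 side chain. C5 is controlled by the stereospecific anti addition, follows from C6 and is erased in step 19. The step needs regioselectivity (secured by tertiary versus secondary carbon), facial selectivity (secured by the equatorial C3 branch together with the Z alkene) and chemoselectivity (secured by the higher nucleophilicity of the trisubstituted alkene over the hindered 1,1-disubstituted ring A alkene). With the C9 hydroxyl masked as its triethylsilyl ether, 5-exo etherification to an oxolane cannot compete.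

Step 19
Reactants: 26 (3S,5S,6S)-3-[(2R)-1-(tert-butyldimethylsilyloxy)propan-2-yl]-6-{2-[(1S)-2,2-dimethyl-6-methylidene-1-(triethylsilyloxy)cyclohexyl]ethyl}-5-iodo-6-methyl-1,2-dioxane
Product: 27 (3S,6R)-3-[(2R)-1-(tert-butyldimethylsilyloxy)propan-2-yl]-6-{2-[(1S)-2,2-dimethyl-6-methylidene-1-(triethylsilyloxy)cyclohexyl]ethyl}-6-methyl-1,2-dioxane
Conditions: Bu3SnH (excess, concentrated), Et3B (cat.), air, toluene, 0 °C
Reagents that add atoms: none
Why: Radical chain dehalogenation: iodine abstraction by the stannyl radical is very fast, and at high Bu3SnH concentration hydrogen transfer to the C5 radical should outrun its attack on O1, which is further disfavoured because the endocyclic O–O bond cannot line up with the radical centre.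

Step 20
Reactants: 27 (3S,6R)-3-[(2R)-1-(tert-butyldimethylsilyloxy)propan-2-yl]-6-{2-[(1S)-2,2-dimethyl-6-methylidene-1-(triethylsilyloxy)cyclohexyl]ethyl}-6-methyl-1,2-dioxane
Product: 28 (2R)-2-[(3S,6R)-6-{2-[(1S)-1-hydroxy-2,2-dimethyl-6-methylidenecyclohexyl]ethyl}-6-methyl-1,2-dioxan-3-yl]propan-1-ol
Conditions: HF·pyridine, pyridine, THF, 0 °C to rt
Reagents that add atoms: none
Why: Fluoride-driven cleavage of both silyl ethers under buffered, non-basic conditions avoids base-induced fragmentation of the secondary peroxide at C3–H.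

Step 21
Reactants: 28 (2R)-2-[(3S,6R)-6-{2-[(1S)-1-hydroxy-2,2-dimethyl-6-methylidenecyclohexyl]ethyl}-6-methyl-1,2-dioxan-3-yl]propan-1-ol
Product: 30 (2S)-2-[(3S,6R)-6-{2-[(1S)-1-hydroxy-2,2-dimethyl-6-methylidenecyclohexyl]ethyl}-6-methyl-1,2-dioxan-3-yl]propanoic acid, via aldehyde 29 (not isolated)
Conditions: TEMPO (cat.), PhI(OAc)2, MeCN–H2O, rt
Reagents that add atoms: water O
Why: Oxoammonium (TEMPO/PhI(OAc)2) oxidation in aqueous medium takes a primary alcohol through the aldehyde hydrate to the acid, cannot oxidise the tertiary carbinol, and is compatible with the alkene, the peroxide and the C2 stereocentre.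

Step 22
Reactants: 30 (2S)-2-[(3S,6R)-6-{2-[(1S)-1-hydroxy-2,2-dimethyl-6-methylidenecyclohexyl]ethyl}-6-methyl-1,2-dioxan-3-yl]propanoic acid
Product: 31 methyl (2S)-2-[(3S,6R)-6-{2-[(1S)-1-hydroxy-2,2-dimethyl-6-methylidenecyclohexyl]ethyl}-6-methyl-1,2-dioxan-3-yl]propanoate
Conditions: TMSCHN2, toluene–MeOH, 0 °C
Reagents that add atoms: trimethylsilyldiazomethane C[Si](C)(C)C=[N+]=[N-]
Why: Methyl ester formation with trimethylsilyldiazomethane is a neutral O-alkylation of the carboxylic acid that leaves C2 and the peroxide untouched.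

Compound list
1 | 4-methylanisole | COc1ccc(C)cc1 | starting material
2 | 1-methoxy-4-methylcyclohexa-1,4-diene | COC1=CCC(C)=CC1 | intermediate
3 | methyl (3Z)-4-methyl-6-oxohex-3-enoate | COC(=O)C/C=C(C)\CC=O | intermediate
4 | methyl (3Z)-6-hydroxy-4-methylhex-3-enoate | COC(=O)C/C=C(C)\CCO | intermediate
5 | methyl (3Z)-6-iodo-4-methylhex-3-enoate | COC(=O)C/C=C(C)\CCI | intermediate
6 | 2,2-dimethylcyclohexan-1-one | CC1(C)CCCCC1=O | starting material
7 | 2-bromo-3,3-dimethylcyclohex-1-ene-1-carbaldehyde | O=CC1=C(Br)C(C)(C)CCC1 | intermediate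
8 | [(3Z)-6-methoxy-3-methyl-6-oxohex-3-en-1-yl]zinc iodide | COC(=O)C/C=C(C)\CC[Zn]I | intermediate
9 | methyl (3Z)-6-(2-formyl-6,6-dimethylcyclohex-1-en-1-yl)-4-methylhex-3-enoate | COC(=O)C/C=C(C)\CCC1=C(C=O)CCCC1(C)C | intermediate
10 | methyl (3Z)-6-[2-(hydroxymethyl)-6,6-dimethylcyclohex-1-en-1-yl]-4-methylhex-3-enoate | COC(=O)C/C=C(C)\CCC1=C(CO)CCCC1(C)C | intermediate
11 | methyl (3Z)-6-[(1S,6S)-6-(hydroxymethyl)-2,2-dimethyl-7-oxabicyclo[4.1.0]heptan-1-yl]-4-methylhex-3-enoate | OC[C@@]12CCCC(C)(C)[C@]1(CC/C(C)=C\CC(=O)OC)O2 | intermediate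
12 | methyl (3Z)-6-[(1S,6R)-6-(iodomethyl)-2,2-dimethyl-7-oxabicyclo[4.1.0]heptan-1-yl]-4-methylhex-3-enoate | IC[C@@]12CCCC(C)(C)[C@]1(CC/C(C)=C\CC(=O)OC)O2 | intermediate
13 | methyl (3Z)-6-[(1S)-1-hydroxy-2,2-dimethyl-6-methylidenecyclohexyl]-4-methylhex-3-enoate | C=C1CCCC(C)(C)[C@@]1(O)CC/C(C)=C\CC(=O)OC | intermediate
14 | methyl (3Z)-6-[(1S)-2,2-dimethyl-6-methylidene-1-(triethylsilyloxy)cyclohexyl]-4-methylhex-3-enoate | C=C1CCCC(C)(C)[C@@]1(O[Si](CC)(CC)CC)CC/C(C)=C\CC(=O)OC | intermediate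
15 | (3Z)-6-[(1S)-2,2-dimethyl-6-methylidene-1-(triethylsilyloxy)cyclohexyl]-4-methylhex-3-enal | C=C1CCCC(C)(C)[C@@]1(O[Si](CC)(CC)CC)CC/C(C)=C\CC=O | intermediate
16 | (4S)-4-benzyl-3-propanoyl-1,3-oxazolidin-2-one | CCC(=O)N1[C@@H](Cc2ccccc2)COC1=O | starting material
17 | (Z)-dibutylboron enolate of 16 | C/C=C(\OB(CCCC)CCCC)N1[C@@H](Cc2ccccc2)COC1=O | intermediate
18 | (4S)-4-benzyl-3-{(2S,3R,5Z)-8-[(1S)-2,2-dimethyl-6-methylidene-1-(triethylsilyloxy)cyclohexyl]-3-hydroxy-2,6-dimethyloct-5-enoyl}-1,3-oxazolidin-2-one | C=C1CCCC(C)(C)[C@@]1(O[Si](CC)(CC)CC)CC/C(C)=C\C[C@@H](O)[C@H](C)C(=O)N1[C@@H](Cc2ccccc2)COC1=O | intermediate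
19 | (2R,3R,5Z)-8-[(1S)-2,2-dimethyl-6-methylidene-1-(triethylsilyloxy)cyclohexyl]-2,6-dimethyloct-5-ene-1,3-diol | C=C1CCCC(C)(C)[C@@]1(O[Si](CC)(CC)CC)CC/C(C)=C\C[C@@H](O)[C@H](C)CO | intermediate
20 | (2R,3R,5Z)-1-(tert-butyldimethylsilyloxy)-8-[(1S)-2,2-dimethyl-6-methylidene-1-(triethylsilyloxy)cyclohexyl]-2,6-dimethyloct-5-en-3-ol | C=C1CCCC(C)(C)[C@@]1(O[Si](CC)(CC)CC)CC/C(C)=C\C[C@@H](O)[C@H](C)CO[Si](C)(C)C(C)(C)C | intermediate
21 | 2,3-dimethylbut-2-ene | CC(C)=C(C)C | starting material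
22 | 2-hydroperoxy-2-methoxypropane | COC(C)(C)OO | intermediate
23 | (2R,3R,5Z)-trifluoromethanesulfonate of 20 | C=C1CCCC(C)(C)[C@@]1(O[Si](CC)(CC)CC)CC/C(C)=C\C[C@@H](OS(=O)(=O)C(F)(F)F)[C@H](C)CO[Si](C)(C)C(C)(C)C | intermediate
24 | (2R,3S,5Z)-1-(tert-butyldimethylsilyloxy)-8-[(1S)-2,2-dimethyl-6-methylidene-1-(triethylsilyloxy)cyclohexyl]-3-[(2-methoxypropan-2-yl)peroxy]-2,6-dimethyloct-5-ene | C=C1CCCC(C)(C)[C@@]1(O[Si](CC)(CC)CC)CC/C(C)=C\C[C@@H]([C@H](C)CO[Si](C)(C)C(C)(C)C)OOC(C)(C)OC | intermediate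
25 | (2R,3S,5Z)-1-(tert-butyldimethylsilyloxy)-8-[(1S)-2,2-dimethyl-6-methylidene-1-(triethylsilyloxy)cyclohexyl]-2,6-dimethyloct-5-en-3-yl hydroperoxide | C=C1CCCC(C)(C)[C@@]1(O[Si](CC)(CC)CC)CC/C(C)=C\C[C@@H]([C@H](C)CO[Si](C)(C)C(C)(C)C)OO | intermediate
26 | (3S,5S,6S)-3-[(2R)-1-(tert-butyldimethylsilyloxy)propan-2-yl]-6-{2-[(1S)-2,2-dimethyl-6-methylidene-1-(triethylsilyloxy)cyclohexyl]ethyl}-5-iodo-6-methyl-1,2-dioxane | C=C1CCCC(C)(C)[C@@]1(O[Si](CC)(CC)CC)CC[C@@]1(C)[C@@H](I)C[C@@H]([C@H](C)CO[Si](C)(C)C(C)(C)C)OO1 | intermediate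
27 | (3S,6R)-3-[(2R)-1-(tert-butyldimethylsilyloxy)propan-2-yl]-6-{2-[(1S)-2,2-dimethyl-6-methylidene-1-(triethylsilyloxy)cyclohexyl]ethyl}-6-methyl-1,2-dioxane | C=C1CCCC(C)(C)[C@@]1(O[Si](CC)(CC)CC)CC[C@@]1(C)CC[C@@H]([C@H](C)CO[Si](C)(C)C(C)(C)C)OO1 | intermediate
28 | (2R)-2-[(3S,6R)-6-{2-[(1S)-1-hydroxy-2,2-dimethyl-6-methylidenecyclohexyl]ethyl}-6-methyl-1,2-dioxan-3-yl]propan-1-ol | C=C1CCCC(C)(C)[C@@]1(O)CC[C@@]1(C)CC[C@@H]([C@H](C)CO)OO1 | intermediate
29 | (2S)-2-[(3S,6R)-6-{2-[(1S)-1-hydroxy-2,2-dimethyl-6-methylidenecyclohexyl]ethyl}-6-methyl-1,2-dioxan-3-yl]propanal | C=C1CCCC(C)(C)[C@@]1(O)CC[C@@]1(C)CC[C@@H]([C@H](C)C=O)OO1 | intermediate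
30 | (2S)-2-[(3S,6R)-6-{2-[(1S)-1-hydroxy-2,2-dimethyl-6-methylidenecyclohexyl]ethyl}-6-methyl-1,2-dioxan-3-yl]propanoic acid | C=C1CCCC(C)(C)[C@@]1(O)CC[C@@]1(C)CC[C@@H]([C@H](C)C(=O)O)OO1 | intermediate
31 | methyl (2S)-2-[(3S,6R)-6-{2-[(1S)-1-hydroxy-2,2-dimethyl-6-methylidenecyclohexyl]ethyl}-6-methyl-1,2-dioxan-3-yl]propanoate (CNP0255906.1) | C=C1CCCC(C)(C)[C@@]1(O)CC[C@@]1(C)CC[C@@H]([C@H](C)C(=O)OC)OO1 | target

Total step count: 22.
Longest linear sequence: 20 steps (steps 1–3, 5–14 and 16–22, from 4-methylanisole).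

Steps most likely to fail

1. Step 16.
The triflate may be lost by E2 elimination toward a diene conjugated with C5=C6. It may also ionise with help from the neighbouring π bond, which would leak configuration at C3. The centre is in addition β-branched, which slows the SN2 path.
The fallback sets out from 20 and replaces the ionising sulfonate by a halide through a triple-inversion sequence. Mitsunobu inversion (4-nitrobenzoic acid, PPh3, DIAD, THF) should give the (3S)-4-nitrobenzoate F1. Methanolysis (K2CO3, MeOH) should then give the (3S)-alcohol F2. Appel bromination (CBr4, PPh3, CH2Cl2) with inversion should give the (3R)-bromide F3. Finally, SN2 displacement with 22 and CsOH·H2O in DMF, again with inversion, comes back to the route at 24.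

2. Step 18.
Closure through a twist-boat instead of the chair would erode facial selectivity at C6. Some 5-exo closure or iodination of the ring A alkene could also intrude.
The fallback sets out from 24 and replaces substrate control of the alkene face by reagent control. Shi epoxidation with the enantiomer of the D-fructose-derived ketone (KHSO5, K2CO3, MeCN–dimethoxymethane–buffer, 0 °C) should give the (5S,6R)-epoxide F4. Aqueous acetic acid frees the epoxy hydroperoxide F5. Catalytic camphorsulfonic acid in CH2Cl2 should then induce 6-endo opening at the tertiary C6 with inversion, which forms the same O1–C6 bond and gives the 5-hydroxy-1,2-dioxane F6. Thiocarbonyldiimidazole converts it into the imidazole-1-carbothioate F7, and Barton–McCombie deoxygenation (Bu3SnH, Et3B, air) comes back to the route at 27.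

3. Step 19.
The C5 radical may displace at O1, which opens the peroxide and forms an oxirane. Stannyl radicals may also attack the O–O bond once the iodide is consumed.
The fallback sets out from 25 and changes the temporary bond from C–I to C–Hg. Cycloperoxymercuration with Hg(OAc)2 in CH2Cl2 (anti, Markovnikov, 6-endo and reversible, so that the chair-derived isomer can accumulate) should give the 5-acetoxymercurio-1,2-dioxane F8. Reduction with NaBH4 in aqueous NaOH at 0 °C then proceeds through an alkylmercury hydride, which is a faster hydrogen donor and needs no tin. This comes back to the route at 27.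

Further compounds
F1 | step 16 | (2R,3S,5Z)-1-(tert-butyldimethylsilyloxy)-8-[(1S)-2,2-dimethyl-6-methylidene-1-(triethylsilyloxy)cyclohexyl]-2,6-dimethyloct-5-en-3-yl 4-nitrobenzoate | C=C1CCCC(C)(C)[C@@]1(O[Si](CC)(CC)CC)CC/C(C)=C\C[C@H](OC(=O)c1ccc(cc1)[N+](=O)[O-])[C@H](C)CO[Si](C)(C)C(C)(C)C
F2 | step 16 | (2R,3S,5Z)-1-(tert-butyldimethylsilyloxy)-8-[(1S)-2,2-dimethyl-6-methylidene-1-(triethylsilyloxy)cyclohexyl]-2,6-dimethyloct-5-en-3-ol | C=C1CCCC(C)(C)[C@@]1(O[Si](CC)(CC)CC)CC/C(C)=C\C[C@H](O)[C@H](C)CO[Si](C)(C)C(C)(C)C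
F3 | step 16 | (2R,3R,5Z)-3-bromo-1-(tert-butyldimethylsilyloxy)-8-[(1S)-2,2-dimethyl-6-methylidene-1-(triethylsilyloxy)cyclohexyl]-2,6-dimethyloct-5-ene | C=C1CCCC(C)(C)[C@@]1(O[Si](CC)(CC)CC)CC/C(C)=C\C[C@@H](Br)[C@H](C)CO[Si](C)(C)C(C)(C)C
F4 | step 18 | (5S,6R)-5,6-epoxide of 24 | C=C1CCCC(C)(C)[C@@]1(O[Si](CC)(CC)CC)CC[C@@]1(C)O[C@H]1C[C@@H]([C@H](C)CO[Si](C)(C)C(C)(C)C)OOC(C)(C)OC
F5 | step 18 | (5S,6R)-5,6-epoxide of 25 | C=C1CCCC(C)(C)[C@@]1(O[Si](CC)(CC)CC)CC[C@@]1(C)O[C@H]1C[C@@H]([C@H](C)CO[Si](C)(C)C(C)(C)C)OO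
F6 | step 18 | (3S,5S,6S)-5-hydroxy analogue of 26 (OH in place of I) | C=C1CCCC(C)(C)[C@@]1(O[Si](CC)(CC)CC)CC[C@@]1(C)[C@@H](O)C[C@@H]([C@H](C)CO[Si](C)(C)C(C)(C)C)OO1
F7 | step 18 | O-(1H-imidazole-1-carbothioyl) derivative of F6 | C=C1CCCC(C)(C)[C@@]1(O[Si](CC)(CC)CC)CC[C@@]1(C)[C@@H](OC(=S)n2ccnc2)C[C@@H]([C@H](C)CO[Si](C)(C)C(C)(C)C)OO1
F8 | step 19 | (3S,5S,6S)-5-(acetoxymercurio) analogue of 26 (HgOAc in place of I) | C=C1CCCC(C)(C)[C@@]1(O[Si](CC)(CC)CC)CC[C@@]1(C)[C@@H]([Hg]OC(C)=O)C[C@@H]([C@H](C)CO[Si](C)(C)C(C)(C)C)OO1
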